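**Plan**
1. Retrosynthesis: cut C2–C3 of the pyranone ring, leaving an aryl ethyl ether next to an α-diazo ethyl ketone; cut O1–ethyl and the ester C–OMe back to a 3,4-dihydrocoumarin whose lactone oxygen is the future O1; cut the C4–H bond of that lactone, the C6 prenyl and C8 propanoyl groups, and finally the coumarin ring to phloroglucinol and ethyl 3-oxohexanoate.
2. Forward: coumarin ring (Pechmann) → C8 acylation → C6 prenylation → silylation (ketone masked as silyl enol ether) → CuH reduction → lactone methanolysis → O-ethylation → diazo transfer → pyranone ring by carbene C–H insertion → desilylation.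
3. Stereochemistry: the side-chain S centre comes from ligand-controlled CuH reduction of the coumarin; C2 (R) and C3 (S), cis, both come from the chiral dirhodium carboxylate in the insertion.
4. Enabling feature: O1 makes the C–H bonds of an O–CH2CH3 group hydridic and the C4 ketone lets C3 carry a diazo group; O1 and the acyl carbon sit on the neighbouring ring carbons C8a and C4a, so the carbene carbon and the O–CH2 carbon are 1,6-related, the distance for closing the six-membered pyranone ring.
5. The coumarin lactone does double duty: it directs acylation to the adjacent carbon and singles out its own oxygen for ethylation.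

Key step: step 9

Assumption: the hand of the chiral catalyst in step 5 ((R)-DTBM-SEGPHOS) is assigned by analogy with simpler substrates; should a first run show the opposite sense, the mirror-image ligand is used with no other change. In step 9, the enantiomer of Rh2(PTTL)4 that delivers 13 is fixed in a first run.

Step 1
Reactants: 1 phloroglucinol; 2 ethyl 3-oxohexanoate
Product: 3 5,7-dihydroxy-4-propylchromen-2-one
Conditions: conc. H2SO4, 0 °C → rt
Reagents that add atoms: none
Why: Pechmann condensation (transesterification, ring C-alkylation by the ketone, dehydration) on the threefold-symmetric, very electron-rich triol can give only one coumarin.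

Step 2
Reactants: 3 5,7-dihydroxy-4-propylchromen-2-one
Product: 4 5,7-dihydroxy-8-propanoyl-4-propylchromen-2-one
Conditions: EtCOCl, AlCl3, 1,2-dichloroethane, 75 °C; aq. HCl; minor 6-acyl isomer removed by crystallisation
Reagents that add atoms: propanoyl chloride, CCC(=O)Cl
Why: Friedel–Crafts acylation is expected at C8, the preferred site in 5,7-dihydroxy-4-alkylcoumarins, which places the ketone next to the lactone oxygen that is to become O1.

Step 3
Reactants: 4 5,7-dihydroxy-8-propanoyl-4-propylchromen-2-one
Product: 5 5,7-dihydroxy-6-(3-methylbut-2-enyl)-8-propanoyl-4-propylchromen-2-one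
Conditions: 2-methylbut-3-en-2-ol, BF3·OEt2, dioxane, rt, stopped at partial conversion
Reagents that add atoms: 2-methylbut-3-en-2-ol, CC(C)(O)C=C
Why: Friedel–Crafts C-prenylation by the dimethylallyl cation should occur at C6, the only unsubstituted ring carbon, and the non-basic medium keeps the lactone closed so that it cannot re-close onto the C5 oxygen.

Step 4
Reactants: 5 5,7-dihydroxy-6-(3-methylbut-2-enyl)-8-propanoyl-4-propylchromen-2-one
Product: 6 5,7-bis(tert-butyldimethylsilyloxy)-8-[(Z)-1-(tert-butyldimethylsilyloxy)prop-1-enyl]-6-(3-methylbut-2-enyl)-4-propylchromen-2-one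
Conditions: TBSOTf (4 equiv), Et3N, CH2Cl2, 0 °C → rt
Reagents that add atoms: tert-butyldimethylsilyl trifluoromethanesulfonate, CC(C)(C)[Si](C)(C)OS(=O)(=O)C(F)(F)F
Why: Silyl triflate and amine silylate both phenols and convert the ethyl ketone into its silyl enol ether (soft enolisation), which hides the ketone from CuH and gives aryl ethers that carry no C–H bond next to oxygen.

Step 5
Reactants: 6 5,7-bis(tert-butyldimethylsilyloxy)-8-[(Z)-1-(tert-butyldimethylsilyloxy)prop-1-enyl]-6-(3-methylbut-2-enyl)-4-propylchromen-2-one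
Product: 7 (4S)-5,7-bis(tert-butyldimethylsilyloxy)-8-[(Z)-1-(tert-butyldimethylsilyloxy)prop-1-enyl]-6-(3-methylbut-2-enyl)-4-propylchroman-2-one
Conditions: Cu(OAc)2·H2O (3 mol%), (R)-DTBM-SEGPHOS (3 mol%), (EtO)2MeSiH, t-BuOH, toluene, rt
Reagents that add atoms: none
Why: Ligated CuH asymmetric conjugate reduction of a coumarin delivers hydride to C4 on the face chosen by the bisphosphine and tert-butanol protonates the copper enolate, which sets the S centre while the silyl enol ether and the trisubstituted prenyl alkene are inert.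

Step 6
Reactants: 7 (4S)-5,7-bis(tert-butyldimethylsilyloxy)-8-[(Z)-1-(tert-butyldimethylsilyloxy)prop-1-enyl]-6-(3-methylbut-2-enyl)-4-propylchroman-2-one
Product: 9 methyl (3S)-3-[4,6-bis(tert-butyldimethylsilyloxy)-2-hydroxy-5-(3-methylbut-2-enyl)-3-propanoylphenyl]hexanoate, via ketone lactone 8 (not isolated)
Conditions: (1S)-10-camphorsulfonic acid (0.2 equiv), MeOH/CH2Cl2, rt → 40 °C; NaHCO3 quench
Reagents that add atoms: methanol, CO
Why: Acid-catalysed methanolysis cleaves the silyl enol ether and then transesterifies the aryl lactone, the freed phenol being held open by its hydrogen bond to the new ketone, while aryl silyl ethers tolerate this mild acid.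

Step 7
Reactants: 9 methyl (3S)-3-[4,6-bis(tert-butyldimethylsilyloxy)-2-hydroxy-5-(3-methylbut-2-enyl)-3-propanoylphenyl]hexanoate
Product: 10 methyl (3S)-3-[4,6-bis(tert-butyldimethylsilyloxy)-2-ethoxy-5-(3-methylbut-2-enyl)-3-propanoylphenyl]hexanoate
Conditions: EtOH, PPh3, DIAD, THF, 0 °C → rt
Reagents that add atoms: ethanol, CCO
Why: Mitsunobu etherification alkylates the only free phenol, acidic through its ortho ketone, under neutral conditions that spare the aryl silyl ethers and the ester.

Step 8
Reactants: 10 methyl (3S)-3-[4,6-bis(tert-butyldimethylsilyloxy)-2-ethoxy-5-(3-methylbut-2-enyl)-3-propanoylphenyl]hexanoate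
Product: 12 methyl (3S)-3-[4,6-bis(tert-butyldimethylsilyloxy)-3-(2-diazopropanoyl)-2-ethoxy-5-(3-methylbut-2-enyl)phenyl]hexanoate, via trifluoroacetyl diketone 11 (not isolated)
Conditions: LiN(SiMe3)2, THF, −78 °C; CF3CO2CH2CF3; then MsN3, Et3N, H2O (1 equiv), MeCN, rt
Reagents that add atoms: 2,2,2-trifluoroethyl trifluoroacetate, O=C(OCC(F)(F)F)C(F)(F)F (trifluoroacetyl group of 11 only); methanesulfonyl azide, CS(=O)(=O)N=[N+]=[N-] (N2 of 12)
Why: Detrifluoroacetylative diazo transfer: the ketone, more acidic than the ester, is enolised and trifluoroacetylated at −78 °C, and the activated 1,3-diketone takes N2 from the sulfonyl azide with loss of the trifluoroacetyl group.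

Step 9
Reactants: 12 methyl (3S)-3-[4,6-bis(tert-butyldimethylsilyloxy)-3-(2-diazopropanoyl)-2-ethoxy-5-(3-methylbut-2-enyl)phenyl]hexanoate
Product: 13 methyl (3S)-3-[(2R,3S)-5,7-bis(tert-butyldimethylsilyloxy)-2,3-dimethyl-6-(3-methylbut-2-enyl)-4-oxochroman-8-yl]hexanoate
Conditions: Rh2(PTTL)4 (dirhodium tetrakis[N-phthaloyl-tert-leucinate], 1 mol%) of the handedness required for 13, toluene, −40 → 0 °C, slow addition of 12 at high dilution
Reagents that add atoms: none
Why: Loss of N2 at the dirhodium core gives an electrophilic rhodium carbene at C3, which inserts into a C–H bond of the O–CH2 group of the ortho ethoxy substituent through a three-centre, hydride-transfer-like transition state with retention at carbon, forming the C2–C3 bond; the closest known reaction type is the dirhodium-carboxylate-catalysed intramolecular C–H insertion of 2-diazo-1-(2-alkoxyaryl)propan-1-ones to cis-2,3-disubstituted chroman-4-ones. The pyranone ring closes as a six-membered ring by 1,6-insertion through a chair-like array of C3, C4, C4a, C8a, O1 and C2. C2 (R) is set by which of the two diastereotopic O–CH2 hydrogens is replaced and C3 (S) by the carbene face presented, both chosen by the chiral carboxylate wall of the catalyst (the side-chain centre can only reinforce or erode this), and the methyl groups should end up cis because the ethoxy methyl sits pseudo-equatorial while the carbene methyl turns away from the catalyst. Site selectivity is secured because the ethoxy C–H bonds are the only ones next to oxygen within reach of C3 (the other ortho oxygen carries a silyl group whose nearest C–H bonds are unactivated and 1,7-related) and because the prenyl alkene, meta to the acyl group, cannot be reached intramolecularly and is kept from intermolecular cyclopropanation by slow addition. Insertion must also beat 1,2-hydride shift from the C3 methyl group and oxonium ylide formation, for which the bulky, electron-poor phthalimido carboxylate ligands and low temperature are chosen. The cis isomer is the kinetic one and is kept away from base from here on.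

Step 10
Reactants: 13 methyl (3S)-3-[(2R,3S)-5,7-bis(tert-butyldimethylsilyloxy)-2,3-dimethyl-6-(3-methylbut-2-enyl)-4-oxochroman-8-yl]hexanoate
Product: 14 methyl (3S)-3-[(2R,3S)-5,7-dihydroxy-2,3-dimethyl-6-(3-methylbut-2-enyl)-4-oxochroman-8-yl]hexanoate
Conditions: HF·pyridine, pyridine, THF, 0 °C → rt
Reagents that add atoms: none
Why: Fluoride cleavage of the two aryl silyl ethers in a buffered, mildly acidic medium avoids the base that would epimerise C3 and leaves the prenyl group and the methyl ester untouched.

**Compound list**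
1 | phloroglucinol | Oc1cc(O)cc(O)c1 | starting material
2 | ethyl 3-oxohexanoate | CCCC(=O)CC(=O)OCC | starting material
3 | 5,7-dihydroxy-4-propylchromen-2-one | CCCC1=CC(=O)Oc2cc(O)cc(O)c12 | intermediate
4 | 5,7-dihydroxy-8-propanoyl-4-propylchromen-2-one | CCCC1=CC(=O)Oc2c1c(O)cc(O)c2C(=O)CC | intermediate
5 | 5,7-dihydroxy-6-(3-methylbut-2-enyl)-8-propanoyl-4-propylchromen-2-one | CCCC1=CC(=O)Oc2c1c(O)c(CC=C(C)C)c(O)c2C(=O)CC | intermediate
6 | 5,7-bis(tert-butyldimethylsilyloxy)-8-[(Z)-1-(tert-butyldimethylsilyloxy)prop-1-enyl]-6-(3-methylbut-2-enyl)-4-propylchromen-2-one | CCCC1=CC(=O)Oc2c1c(O[Si](C)(C)C(C)(C)C)c(CC=C(C)C)c(O[Si](C)(C)C(C)(C)C)c2/C(O[Si](C)(C)C(C)(C)C)=C/C | intermediate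
7 | (4S)-5,7-bis(tert-butyldimethylsilyloxy)-8-[(Z)-1-(tert-butyldimethylsilyloxy)prop-1-enyl]-6-(3-methylbut-2-enyl)-4-propylchroman-2-one | CCC[C@H]1CC(=O)Oc2c1c(O[Si](C)(C)C(C)(C)C)c(CC=C(C)C)c(O[Si](C)(C)C(C)(C)C)c2/C(O[Si](C)(C)C(C)(C)C)=C/C | intermediate
8 | (4S)-5,7-bis(tert-butyldimethylsilyloxy)-6-(3-methylbut-2-enyl)-8-propanoyl-4-propylchroman-2-one | CCC[C@H]1CC(=O)Oc2c1c(O[Si](C)(C)C(C)(C)C)c(CC=C(C)C)c(O[Si](C)(C)C(C)(C)C)c2C(=O)CC | intermediate (not isolated)
9 | methyl (3S)-3-[4,6-bis(tert-butyldimethylsilyloxy)-2-hydroxy-5-(3-methylbut-2-enyl)-3-propanoylphenyl]hexanoate | CCC[C@@H](CC(=O)OC)c1c(O)c(C(=O)CC)c(O[Si](C)(C)C(C)(C)C)c(CC=C(C)C)c1O[Si](C)(C)C(C)(C)C | intermediate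
10 | methyl (3S)-3-[4,6-bis(tert-butyldimethylsilyloxy)-2-ethoxy-5-(3-methylbut-2-enyl)-3-propanoylphenyl]hexanoate | CCC[C@@H](CC(=O)OC)c1c(OCC)c(C(=O)CC)c(O[Si](C)(C)C(C)(C)C)c(CC=C(C)C)c1O[Si](C)(C)C(C)(C)C | intermediate
11 | methyl (3S)-3-[4,6-bis(tert-butyldimethylsilyloxy)-2-ethoxy-5-(3-methylbut-2-enyl)-3-(4,4,4-trifluoro-2-methyl-3-oxobutanoyl)phenyl]hexanoate (epimers at the diketone carbon, largely enolised) | CCC[C@@H](CC(=O)OC)c1c(OCC)c(C(=O)C(C)C(=O)C(F)(F)F)c(O[Si](C)(C)C(C)(C)C)c(CC=C(C)C)c1O[Si](C)(C)C(C)(C)C | intermediate (not isolated)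
12 | methyl (3S)-3-[4,6-bis(tert-butyldimethylsilyloxy)-3-(2-diazopropanoyl)-2-ethoxy-5-(3-methylbut-2-enyl)phenyl]hexanoate | CCC[C@@H](CC(=O)OC)c1c(OCC)c(C(=O)C(C)=[N+]=[N-])c(O[Si](C)(C)C(C)(C)C)c(CC=C(C)C)c1O[Si](C)(C)C(C)(C)C | intermediate
13 | methyl (3S)-3-[(2R,3S)-5,7-bis(tert-butyldimethylsilyloxy)-2,3-dimethyl-6-(3-methylbut-2-enyl)-4-oxochroman-8-yl]hexanoate | CCC[C@@H](CC(=O)OC)c1c(O[Si](C)(C)C(C)(C)C)c(CC=C(C)C)c(O[Si](C)(C)C(C)(C)C)c2c1O[C@H](C)[C@H](C)C2=O | intermediate
14 | methyl (3S)-3-[(2R,3S)-5,7-dihydroxy-2,3-dimethyl-6-(3-methylbut-2-enyl)-4-oxochroman-8-yl]hexanoate | CCC[C@@H](CC(=O)OC)c1c(O)c(CC=C(C)C)c(O)c2c1O[C@H](C)[C@H](C)C2=O | target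

Total step count: 10. Longest linear sequence: 10 steps (fully linear, 1 and 2 to 14).

**Steps most likely to fail**

Step 9. The rhodium carbene may be diverted into 1,2-hydride shift to the aryl vinyl ketone, or into attack on an ether oxygen with silyl or alkyl transfer. Catalyst and side-chain centre may also be mismatched, giving poor facial selectivity. The fallback sets out from 9 and returns at 13. Heating 9 with Ac2O and NaOAc (Kostanecki–Robinson reaction) should close the ring by acylation, Claisen-type C2–C3 bond formation and dehydration. This gives methyl (3S)-3-[5,7-bis(tert-butyldimethylsilyloxy)-2,3-dimethyl-6-(3-methylbut-2-enyl)-4-oxochromen-8-yl]hexanoate F1. Enantioselective conjugate reduction of this chromone with Cu(OAc)2·H2O, DTBM-SEGPHOS and (EtO)2MeSiH would set C2. Protonation of the enolate by tert-butanol at low temperature, on the face away from the C2 methyl group, would set C3 cis and give 13.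

Step 5. Hydride delivery to C4 may be slow because of the peri silyloxy group, and enantiofacial discrimination on this electron-rich coumarin may be low. The fallback makes the C4–propyl bond instead of the C4–H bond; it sets out from 1 and returns at 7.
- Pechmann reaction of 1 with ethyl propiolate (ZnCl2, 100 °C) gives 5,7-dihydroxychromen-2-one F2.
- Acylation as in step 2 gives 5,7-dihydroxy-8-propanoylchromen-2-one F3.
- Prenylation as in step 3 gives 5,7-dihydroxy-6-(3-methylbut-2-enyl)-8-propanoylchromen-2-one F4.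
- Silylation as in step 4 gives 5,7-bis(tert-butyldimethylsilyloxy)-8-[(Z)-1-(tert-butyldimethylsilyloxy)prop-1-enyl]-6-(3-methylbut-2-enyl)chromen-2-one F5.
- Copper-catalysed asymmetric conjugate addition of n-PrMgBr (CuBr·SMe2, Josiphos-type ferrocenyl diphosphine, CH2Cl2, −78 °C; NH4Cl work-up) to the unsubstituted C4 of F5 should then give 7.

Step 3. Under the Lewis acid the new prenyl group may cyclise onto a neighbouring hydroxyl to a chroman, or alkylation may stall. The fallback sets out from 4 and returns at 5. Pd(PPh3)4-catalysed O-allylation (Tsuji–Trost) of the free, non-chelated C5 hydroxyl with tert-butyl 2-methylbut-3-en-2-yl carbonate in THF at 0 °C should give 7-hydroxy-5-(2-methylbut-3-en-2-yloxy)-8-propanoyl-4-propylchromen-2-one F6. Aromatic Claisen rearrangement in toluene at 100 °C moves the allyl unit with transposition to C6, the only free ortho carbon, giving 5.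

**Further compounds**
F1 | step 9 | methyl (3S)-3-[5,7-bis(tert-butyldimethylsilyloxy)-2,3-dimethyl-6-(3-methylbut-2-enyl)-4-oxochromen-8-yl]hexanoate | CCC[C@@H](CC(=O)OC)c1c(O[Si](C)(C)C(C)(C)C)c(CC=C(C)C)c(O[Si](C)(C)C(C)(C)C)c2c1OC(C)=C(C)C2=O
F2 | step 5 | 5,7-dihydroxychromen-2-one | O=C1C=Cc2c(O)cc(O)cc2O1
F3 | step 5 | 5,7-dihydroxy-8-propanoylchromen-2-one | CCC(=O)c1c(O)cc(O)c2C=CC(=O)Oc12
F4 | step 5 | 5,7-dihydroxy-6-(3-methylbut-2-enyl)-8-propanoylchromen-2-one | CCC(=O)c1c(O)c(CC=C(C)C)c(O)c2C=CC(=O)Oc12
F5 | step 5 | 5,7-bis(tert-butyldimethylsilyloxy)-8-[(Z)-1-(tert-butyldimethylsilyloxy)prop-1-enyl]-6-(3-methylbut-2-enyl)chromen-2-one | C/C=C(\O[Si](C)(C)C(C)(C)C)c1c(O[Si](C)(C)C(C)(C)C)c(CC=C(C)C)c(O[Si](C)(C)C(C)(C)C)c2C=CC(=O)Oc12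
F6 | step 3 | 7-hydroxy-5-(2-methylbut-3-en-2-yloxy)-8-propanoyl-4-propylchromen-2-one | CCCC1=CC(=O)Oc2c1c(OC(C)(C)C=C)cc(O)c2C(=O)CC
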